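The plan cuts two aryl–carbon bonds of the benzo ring at once, C4–C4a and C1–C8a. C4a and C8a are adjacent ring atoms, and C8a has the oxygen-bearing C8 as its other neighbour, so an aryne across C4a–C8a is polarised for nucleophilic attack at C4a. Fluoride unmasks this aryne from 3,5-bis(benzyloxy)-2-(trimethylsilyl)phenyl triflate. Dimethyl malonate is spliced in by cleavage of one CH2–CO2Me bond, which gives in one operation a homophthalate holding C4, C3 and C1. C3, as its Weinreb amide, then acylates an epoxide-derived alkyne. The ynone is reduced enantioselectively, and a single hydrogenation with lactonisation ends the route.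

Key step: step 4

Remark on locants: isochromanone numbering (C1, C3, C4, C4a–C8a) is used for the core and C1'–C11' for the side chain. The target is (3R,6'S).
Remark on protecting groups: the phenol oxygens travel as benzyl ethers. Methyl ethers would need a boron or aluminium halide at the end, next to a free secondary alcohol and a lactone.
Remark on the C3 ketone: a saturated C3 ketone would offer a chiral reductant two similar CH2 arms, so C1'–C2' is carried as an alkyne until C3 is set.
Assumption: compounds 1, 8, 12 and 14 are taken as catalogue compounds.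

Step 1
Reactants: 1 3,5-bis(benzyloxy)phenol
Product: 2 3,5-bis(benzyloxy)phenyl isopropylcarbamate
Conditions: i-PrNCO, Et3N (cat.), CH2Cl2, rt
Reagents that add atoms: isopropyl isocyanate, CC(C)N=C=O
Why: Amine-catalysed addition of the phenol to the isocyanate (O-carbamoylation) should be clean and installs a strong director for ortho-metalation that can later be removed under mild base.

Step 2
Reactants: 2 3,5-bis(benzyloxy)phenyl isopropylcarbamate
Product: 5 3,5-bis(benzyloxy)-2-(trimethylsilyl)phenyl isopropylcarbamate, via N-TBS carbamate 3 (not isolated), via N-TBS 2-TMS carbamate 4 (not isolated)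
Conditions: TBSOTf, TMEDA, Et2O, 0 °C to rt; n-BuLi, TMEDA, −78 °C; TMSCl, −78 °C to rt; aq NaHSO4
Reagents that add atoms: chlorotrimethylsilane, C[Si](C)(C)Cl; tert-butyldimethylsilyl triflate, CC(C)(C)[Si](C)(C)OS(=O)(=O)C(F)(F)F (its silyl group is kept only in 3 and 4)
Why: Directed ortho-metalation: transient N-silylation masks the N–H, the carbamate and the adjacent benzyloxy group then act together so that n-BuLi/TMEDA should remove H-2 (H-6 is equivalent by symmetry) faster than H-4 or a benzylic proton at −78 °C, TMSCl traps the aryllithium, and the N–Si bond is hydrolysed in the acidic work-up.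

Step 3
Reactants: 5 3,5-bis(benzyloxy)-2-(trimethylsilyl)phenyl isopropylcarbamate
Product: 7 3,5-bis(benzyloxy)-2-(trimethylsilyl)phenyl trifluoromethanesulfonate, via 2-silylphenol 6 (not isolated)
Conditions: Et2NH, DBU, MeCN, 40 °C; then PhNTf2, rt
Reagents that add atoms: N-phenylbis(trifluoromethanesulfonimide), O=S(=O)(N(c1ccccc1)S(=O)(=O)C(F)(F)F)C(F)(F)F
Why: DBU induces E1cB loss of isopropyl isocyanate, which Et2NH scavenges as a urea, and the phenoxide is O-sulfonylated by PhNTf2 in the same flask, so the electron-rich ortho-silylphenol 6, prone to protodesilylation, is never handled.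

Step 4
Reactants: 7 3,5-bis(benzyloxy)-2-(trimethylsilyl)phenyl trifluoromethanesulfonate; 8 dimethyl malonate
Product: 10 methyl 2,4-bis(benzyloxy)-6-(2-methoxy-2-oxoethyl)benzoate (dimethyl 3,5-bis(benzyloxy)homophthalate), via 3,5-bis(benzyloxy)benzyne 9 (not isolated)
Conditions: 8 (2 equiv), KF, 18-crown-6, THF, 0 °C to rt
Reagents that add atoms: none
Why: Fluoride attacks silicon and triflate leaves, which gives aryne 9 with its triple bond between the future C4a and C8a. The malonate enolate carbon bonds to C4a, the aryl anion left at C8a adds to one ester carbonyl (4-exo-trig) to a short-lived benzocyclobutenoxide, and this fragments to the benzylic ester enolate, which is protonated by fresh malonate. The reaction type is the known acyl-alkylation of arynes, that is, aryne insertion into the C–C sigma bond of malonates and beta-keto esters. No permanent ring is closed and no stereocentre is formed. The selectivity needed is regioselectivity on an unsymmetrical aryne, and it is secured by the C8 benzyloxy group, whose inductive pull distorts the triple bond and stabilises charge at C8a, so the nucleophile goes to C4a. Excess malonate should hold back a second arylation of the product enolate.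

Step 5
Reactants: 10 methyl 2,4-bis(benzyloxy)-6-(2-methoxy-2-oxoethyl)benzoate
Product: 11 methyl 2,4-bis(benzyloxy)-6-{2-[methoxy(methyl)amino]-2-oxoethyl}benzoate
Conditions: MeNH(OMe)·HCl, AlMe3, CH2Cl2, 0 °C to rt; aq potassium sodium tartrate
Reagents that add atoms: N,O-dimethylhydroxylamine hydrochloride, CNOC.Cl
Why: Weinreb amidation (aminolysis of an ester by an aluminium amide): the arylacetic ester is unhindered whereas the benzoate has two ortho substituents and two alkoxy donors, so only the aliphatic ester should react, and the weakly basic aluminium amide avoids enolisation of the acidic benzylic CH2.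

Step 6
Reactants: 12 rac-1,2-epoxyheptane (2-pentyloxirane)
Product: 13 (S)-1,2-epoxyheptane
Conditions: (S,S)-(salen)Co(OAc) (0.5 mol %; salen = N,N'-bis(3,5-di-tert-butylsalicylidene)cyclohexane-1,2-diamine dianion), H2O (0.55 equiv), neat, 0 °C to rt; distillation
Reagents that add atoms: none
Why: Jacobsen hydrolytic kinetic resolution: the (S,S)-catalyst hydrolyses the (R)-epoxide much faster, so the (S)-epoxide, which carries the future C6' configuration, remains and is distilled from the diol.

Step 7
Reactants: 14 (4-bromobut-1-yn-1-yl)trimethylsilane; 13 (S)-1,2-epoxyheptane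
Product: 16 (S)-1-(trimethylsilyl)undec-1-yn-6-ol, via butynyl Grignard reagent 15 (not isolated)
Conditions: 14, Mg, THF, rt to 40 °C; then CuBr·SMe2 (10 mol %), 13, THF, −40 to 0 °C; aqueous work-up
Reagents that add atoms: magnesium, [Mg] (kept only in 15)
Why: Copper-catalysed SN2 opening of a terminal epoxide by a Grignard reagent takes place at the unsubstituted carbon, so the C–O stereocentre is not touched and stays (S).

Step 8
Reactants: 16 (S)-1-(trimethylsilyl)undec-1-yn-6-ol
Product: 18 (S)-6-(benzyloxy)undec-1-yne, via silylalkyne benzyl ether 17 (not isolated)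
Conditions: NaH, BnBr, Bu4NI (cat.), THF–DMF, 0 °C to rt; then MeOH, K2CO3, rt
Reagents that add atoms: benzyl bromide, BrCc1ccccc1
Why: Williamson etherification followed by base-catalysed methanolysis of the alkynyl C–Si bond leaves the carbinol C–O bond alone, and the benzyl ether later prevents oxa-Michael closure onto the ynone and dehydrogenation of C6' by the ruthenium catalyst.

Step 9
Reactants: 18 (S)-6-(benzyloxy)undec-1-yne; 11 methyl 2,4-bis(benzyloxy)-6-{2-[methoxy(methyl)amino]-2-oxoethyl}benzoate
Product: 20 methyl 2,4-bis(benzyloxy)-6-[(8S)-8-(benzyloxy)-2-oxotridec-3-yn-1-yl]benzoate, via lithium acetylide 19 (not isolated)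
Conditions: 18, n-BuLi, THF, −78 °C; then 11, −78 to −30 °C; inverse quench into cold 1 M HCl
Reagents that add atoms: n-butyllithium, [Li]CCCC (lithium kept only in 19)
Why: Weinreb ketone synthesis: the acetylide should add once because the chelated adduct holds until the quench, the hindered benzoate is left alone, an acetylide is a poor kinetic base toward the benzylic CH2, and the acidic inverse quench keeps the released amine from adding to the ynone.

Step 10
Reactants: 20 methyl 2,4-bis(benzyloxy)-6-[(8S)-8-(benzyloxy)-2-oxotridec-3-yn-1-yl]benzoate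
Product: 21 methyl 2,4-bis(benzyloxy)-6-[(2S,8S)-8-(benzyloxy)-2-hydroxytridec-3-yn-1-yl]benzoate
Conditions: Ru[(S,S)-TsNCHPhCHPhNH](p-cymene) (2–5 mol %), i-PrOH (CH2Cl2 co-solvent), rt
Reagents that add atoms: none
Why: Noyori asymmetric transfer hydrogenation of an alkynyl ketone: the catalyst tells the linear alkynyl arm from the sp3 CH2Ar arm, the (S,S)-complex should give the (S)-propargylic alcohol, and this centre becomes (3R) once the alkyne is saturated because the CIP ranks of its two carbon arms swap while the geometry stays.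

Step 11
Reactants: 21 methyl 2,4-bis(benzyloxy)-6-[(2S,8S)-8-(benzyloxy)-2-hydroxytridec-3-yn-1-yl]benzoate
Product: 23 (3R)-6,8-dihydroxy-3-[(6S)-6-hydroxyundecyl]-3,4-dihydro-1H-isochromen-1-one, via tetrahydroxy ester 22 (not isolated)
Conditions: H2 (1 atm), Pd/C (10 wt % Pd), EtOAc–MeOH, rt; filter, concentrate; p-TsOH·H2O (10 mol %), toluene, 60 °C
Reagents that add atoms: none
Why: Heterogeneous hydrogenation saturates the alkyne and hydrogenolyses all three benzyl ethers at their benzylic C–O bonds, so both stereocentres stay, and acid-catalysed lactonisation of the C3 hydroxyl onto the neighbouring ester (6-exo-trig, acyl–oxygen cleavage, retention at C3) closes the ring, whereas the C6' hydroxyl would have to form a twelve-membered ring.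

Compound list
1 | 3,5-bis(benzyloxy)phenol | Oc1cc(OCc2ccccc2)cc(OCc2ccccc2)c1 | starting material
2 | 3,5-bis(benzyloxy)phenyl isopropylcarbamate | CC(C)NC(=O)Oc1cc(OCc2ccccc2)cc(OCc2ccccc2)c1 | intermediate
3 | 3,5-bis(benzyloxy)phenyl N-(tert-butyldimethylsilyl)-N-isopropylcarbamate | CC(C)N(C(=O)Oc1cc(OCc2ccccc2)cc(OCc2ccccc2)c1)[Si](C)(C)C(C)(C)C | intermediate
4 | 3,5-bis(benzyloxy)-2-(trimethylsilyl)phenyl N-(tert-butyldimethylsilyl)-N-isopropylcarbamate | CC(C)N(C(=O)Oc1cc(OCc2ccccc2)cc(OCc2ccccc2)c1[Si](C)(C)C)[Si](C)(C)C(C)(C)C | intermediate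
5 | 3,5-bis(benzyloxy)-2-(trimethylsilyl)phenyl isopropylcarbamate | CC(C)NC(=O)Oc1cc(OCc2ccccc2)cc(OCc2ccccc2)c1[Si](C)(C)C | intermediate
6 | 3,5-bis(benzyloxy)-2-(trimethylsilyl)phenol | C[Si](C)(C)c1c(O)cc(OCc2ccccc2)cc1OCc1ccccc1 | intermediate
7 | 3,5-bis(benzyloxy)-2-(trimethylsilyl)phenyl trifluoromethanesulfonate | C[Si](C)(C)c1c(OCc2ccccc2)cc(OCc2ccccc2)cc1OS(=O)(=O)C(F)(F)F | intermediate
8 | dimethyl malonate | COC(=O)CC(=O)OC | starting material
9 | 3,5-bis(benzyloxy)benzyne (1,2-didehydro-3,5-bis(benzyloxy)benzene) | C1#CC(OCc2ccccc2)=CC(OCc2ccccc2)=C1 | intermediate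
10 | methyl 2,4-bis(benzyloxy)-6-(2-methoxy-2-oxoethyl)benzoate | COC(=O)Cc1cc(OCc2ccccc2)cc(OCc2ccccc2)c1C(=O)OC | intermediate
11 | methyl 2,4-bis(benzyloxy)-6-{2-[methoxy(methyl)amino]-2-oxoethyl}benzoate | CON(C)C(=O)Cc1cc(OCc2ccccc2)cc(OCc2ccccc2)c1C(=O)OC | intermediate
12 | rac-1,2-epoxyheptane | CCCCCC1CO1 | starting material
13 | (S)-1,2-epoxyheptane | CCCCC[C@H]1CO1 | intermediate
14 | (4-bromobut-1-yn-1-yl)trimethylsilane | C[Si](C)(C)C#CCCBr | starting material
15 | [4-(trimethylsilyl)but-3-yn-1-yl]magnesium bromide | C[Si](C)(C)C#CCC[Mg]Br | intermediate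
16 | (S)-1-(trimethylsilyl)undec-1-yn-6-ol | CCCCC[C@H](O)CCCC#C[Si](C)(C)C | intermediate
17 | (S)-[6-(benzyloxy)undec-1-yn-1-yl]trimethylsilane | CCCCC[C@H](OCc1ccccc1)CCCC#C[Si](C)(C)C | intermediate
18 | (S)-6-(benzyloxy)undec-1-yne | CCCCC[C@H](OCc1ccccc1)CCCC#C | intermediate
19 | lithium (S)-6-(benzyloxy)undec-1-yn-1-ide | CCCCC[C@H](OCc1ccccc1)CCCC#C[Li] | intermediate
20 | methyl 2,4-bis(benzyloxy)-6-[(8S)-8-(benzyloxy)-2-oxotridec-3-yn-1-yl]benzoate | CCCCC[C@H](OCc1ccccc1)CCCC#CC(=O)Cc1cc(OCc2ccccc2)cc(OCc2ccccc2)c1C(=O)OC | intermediate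
21 | methyl 2,4-bis(benzyloxy)-6-[(2S,8S)-8-(benzyloxy)-2-hydroxytridec-3-yn-1-yl]benzoate | CCCCC[C@H](OCc1ccccc1)CCCC#C[C@@H](O)Cc1cc(OCc2ccccc2)cc(OCc2ccccc2)c1C(=O)OC | intermediate
22 | methyl 2,4-dihydroxy-6-[(2R,8S)-2,8-dihydroxytridecyl]benzoate | CCCCC[C@H](O)CCCCC[C@@H](O)Cc1cc(O)cc(O)c1C(=O)OC | intermediate
23 | (3R)-6,8-dihydroxy-3-[(6S)-6-hydroxyundecyl]-3,4-dihydro-1H-isochromen-1-one | CCCCC[C@H](O)CCCCC[C@@H]1Cc2cc(O)cc(O)c2C(=O)O1 | target

Total step count: 11
Longest linear sequence: 8 steps (steps 1–5 and 9–11). The side-chain branch (steps 6–8) joins at step 9.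

Steps most likely to fail

1. Step 4 (aryne insertion).
- What may go wrong: the aryl anion may be protonated before it closes on the ester, so that plain alpha-arylation replaces insertion. The product enolate may capture a second aryne. A benzylic proton of the flanking benzyloxy group may be transferred to the aryl anion.
- Fallback: the two bonds are made one after the other by known chemistry, setting out from carbamate 2. N-silylation and lithiation as in step 2 (through 3), with methyl chloroformate as the electrophile, should give methyl 2,4-bis(benzyloxy)-6-{[N-(tert-butyldimethylsilyl)-N-isopropylcarbamoyl]oxy}benzoate F1. The acidic work-up should convert it to methyl 2,4-bis(benzyloxy)-6-[(isopropylcarbamoyl)oxy]benzoate F2, so C1–C8a is made by directed metalation. Et2NH/DBU in MeCN should free methyl 2,4-bis(benzyloxy)-6-hydroxybenzoate F3. Tf2O/pyridine should then give methyl 2,4-bis(benzyloxy)-6-{[(trifluoromethyl)sulfonyl]oxy}benzoate F4. A Negishi coupling with the Reformatsky reagent BrZnCH2CO2Me (Pd2(dba)3, XPhos, THF, 60 °C) forms C4–C4a and comes back to the route at 10.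

2. Step 9 (acetylide acylation).
- What may go wrong: the acidic benzylic CH2 of the amide may be deprotonated instead of the carbonyl being attacked. The released amine may add in conjugate fashion during the quench. The benzylic ynone may undergo base-induced enol-lactonisation.
- Fallback: the ynone is given up. C3 is set by reagent-controlled allylation and the chain is joined by metathesis, setting out from 11 and 13. i-Bu2AlH (THF, −78 °C) should reduce the amide to methyl 2,4-bis(benzyloxy)-6-(2-oxoethyl)benzoate F5. Brown allylation with (+)-Ipc2B(allyl) (from the (−)-alpha-pinene series, Et2O, −78 °C) follows. Oxidative work-up and brief K2CO3/MeOH treatment then close the alkoxide onto the ester, which should give (3R)-3-allyl-6,8-bis(benzyloxy)-3,4-dihydro-1H-isochromen-1-one F6. Separately, 13 is opened with allylMgBr (CuBr·SMe2 cat., THF, −40 °C) to (S)-dec-1-en-5-ol F7, which needs no protection. Cross metathesis of F6 with excess F7 (second-generation Hoveyda–Grubbs catalyst, CH2Cl2, 40 °C) should give (3R)-6,8-bis(benzyloxy)-3-[(2E,6S)-6-hydroxyundec-2-en-1-yl]-3,4-dihydro-1H-isochromen-1-one F8. H2 over Pd/C then saturates the alkene, removes both benzyl groups and comes back to the route at 23.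

3. Step 11 (global hydrogenation and lactonisation).
- What may go wrong: the allylic alcohol formed half-way may isomerise on palladium to the ketone, with loss of the C3 centre. The propargylic or allylic C–O bond may be hydrogenolysed. Ring closure may be sluggish once the free phenols deactivate the ester.
- Fallback: the events are separated and the lactone is closed before the phenols are freed, setting out from 21. Metal-free diimide reduction (TsNHNH2, NaOAc, DME–H2O, reflux, excess) should give methyl 2,4-bis(benzyloxy)-6-[(2R,8S)-8-(benzyloxy)-2-hydroxytridecyl]benzoate F9. Alkoxide-driven lactonisation (NaH, THF, 0 °C) should give (3R)-6,8-bis(benzyloxy)-3-[(6S)-6-(benzyloxy)undecyl]-3,4-dihydro-1H-isochromen-1-one F10. Hydrogenolysis (H2, Pd/C, EtOAc–MeOH) of a substrate that no longer holds an unsaturated C–O neighbour comes back to the route at 23.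

Further compounds
F1 | step 4 | methyl 2,4-bis(benzyloxy)-6-{[N-(tert-butyldimethylsilyl)-N-isopropylcarbamoyl]oxy}benzoate | COC(=O)c1c(OCc2ccccc2)cc(OCc2ccccc2)cc1OC(=O)N(C(C)C)[Si](C)(C)C(C)(C)C
F2 | step 4 | methyl 2,4-bis(benzyloxy)-6-[(isopropylcarbamoyl)oxy]benzoate | COC(=O)c1c(OCc2ccccc2)cc(OCc2ccccc2)cc1OC(=O)NC(C)C
F3 | step 4 | methyl 2,4-bis(benzyloxy)-6-hydroxybenzoate | COC(=O)c1c(O)cc(OCc2ccccc2)cc1OCc1ccccc1
F4 | step 4 | methyl 2,4-bis(benzyloxy)-6-{[(trifluoromethyl)sulfonyl]oxy}benzoate | COC(=O)c1c(OCc2ccccc2)cc(OCc2ccccc2)cc1OS(=O)(=O)C(F)(F)F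
F5 | step 9 | methyl 2,4-bis(benzyloxy)-6-(2-oxoethyl)benzoate | O=CCc1cc(OCc2ccccc2)cc(OCc2ccccc2)c1C(=O)OC
F6 | step 9 | (3R)-3-allyl-6,8-bis(benzyloxy)-3,4-dihydro-1H-isochromen-1-one | C=CC[C@@H]1Cc2cc(OCc3ccccc3)cc(OCc3ccccc3)c2C(=O)O1
F7 | step 9 | (S)-dec-1-en-5-ol | CCCCC[C@H](O)CCC=C
F8 | step 9 | (3R)-6,8-bis(benzyloxy)-3-[(2E,6S)-6-hydroxyundec-2-en-1-yl]-3,4-dihydro-1H-isochromen-1-one | CCCCC[C@H](O)CC/C=C/C[C@@H]1Cc2cc(OCc3ccccc3)cc(OCc3ccccc3)c2C(=O)O1
F9 | step 11 | methyl 2,4-bis(benzyloxy)-6-[(2R,8S)-8-(benzyloxy)-2-hydroxytridecyl]benzoate | CCCCC[C@H](OCc1ccccc1)CCCCC[C@@H](O)Cc1cc(OCc2ccccc2)cc(OCc2ccccc2)c1C(=O)OC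
F10 | step 11 | (3R)-6,8-bis(benzyloxy)-3-[(6S)-6-(benzyloxy)undecyl]-3,4-dihydro-1H-isochromen-1-one | CCCCC[C@H](OCc1ccccc1)CCCCC[C@@H]1Cc2cc(OCc3ccccc3)cc(OCc3ccccc3)c2C(=O)O1
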